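**Retrosynthetic overview**
1. Target ⇐ hydrogenolysis of the phenol benzyl ether and removal of the primary silyl ether, after acetylation of the tertiary alcohol of a 2-aryl-3-(silyloxymethyl)-4-benzyl-oxolan-4-ol.
2. Oxolane (second ring, formed last) ⇐ 1,4-diol: the primary tosylate is displaced by the benzylic alkoxide (5-exo, benzylic C–O bond untouched) ⇐ LiBH4 opening of an α-oxygenated γ-butyrolactone.
3. Tertiary carbinol ⇐ α-benzylation, then α-hydroxylation of the butyrolactone enolate, both anti to the neighbouring CH2OSi group.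
4. trans-γ-Aryl-β-carboxy-γ-butyrolactone (first ring) ⇐ intermolecular Evans syn-aldol of a succinate-derived N-acyl oxazolidinone with 3,4-dimethoxybenzaldehyde (key C–C bond, sets both CH stereocentres), then lactonisation.
5. Building blocks: (S)-4-benzyl-oxazolidinone, methyl succinyl chloride, veratraldehyde, O-benzylvanillin.

Assumption: the target is read as the (3S,4R,5S)-oxolan-3-yl acetate (aryl trans to CH2OH, benzyl cis to CH2OH, acetoxy trans to CH2OH); enolates and alkoxides generated in situ are treated as the reactive form of the numbered compound.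

**Step 1**
Reactants: 1 (4S)-4-benzyl-1,3-oxazolidin-2-one; 2 methyl 4-chloro-4-oxobutanoate
Product: 3 methyl 4-[(4S)-4-benzyl-2-oxo-1,3-oxazolidin-3-yl]-4-oxobutanoate
Conditions: n-BuLi, THF, −78 °C; then 2, −78 → 0 °C
Reagents that add atoms: none
Why: N-acylation of the lithiated oxazolidinone by the acid chloride (nucleophilic acyl substitution) is fast at −78 °C and leaves the methyl ester untouched.

**Step 2**
Reactants: 3 succinate imide; 4 3,4-dimethoxybenzaldehyde
Product: 6 (4S)-4-benzyl-3-{[(2S,3S)-2-(3,4-dimethoxyphenyl)-5-oxooxolan-3-yl]carbonyl}-1,3-oxazolidin-2-one (trans lactone), via syn-aldol adduct 5 (not isolated)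
Conditions: Bu2BOTf, iPr2NEt, CH2Cl2, 0 °C; 4, −78 → 0 °C; pH 7 buffer, MeOH, 30% H2O2, 0 °C; then PPTS (cat.), PhMe, 50 °C
Reagents that add atoms: none
Why: Evans syn-aldol addition: the Z-boron enolate of the imide adds to the aldehyde through a chair Zimmerman–Traxler transition state on the face away from the auxiliary benzyl group, setting the (3S,4S) pair, and the resulting γ-hydroxy ester lactonises to the trans lactone.

**Step 3**
Reactants: 6 lactone imide
Product: 8 (2S,3S)-2-(3,4-dimethoxyphenyl)-5-oxooxolane-3-carboxylic acid, via peroxy acid 7 (not isolated)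
Conditions: LiOH·H2O, 30% H2O2, THF/H2O (3:1), 0 °C; aq. Na2SO3; 1 M HCl to pH 2
Reagents that add atoms: hydrogen peroxide, OO (acts as LiOOH and supplies the acid OH oxygen)
Why: Hydroperoxide cleavage of the auxiliary attacks the exocyclic imide carbonyl selectively and without epimerisation, sulfite reduces the peroxy acid, and any opened γ-hydroxy acid recloses on acidification.

**Step 4**
Reactants: 8 lactone acid
Product: 9 (4R,5S)-5-(3,4-dimethoxyphenyl)-4-(hydroxymethyl)oxolan-2-one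
Conditions: BH3·SMe2, THF, 0 °C → rt; MeOH quench
Reagents that add atoms: none
Why: Chemoselective borane reduction: a free carboxylic acid is reduced through its acyloxyborane far faster than a lactone, and no stereocentre is touched.

**Step 5**
Reactants: 9 hydroxymethyl lactone
Product: 10 (4R,5S)-4-({[tert-butyl(diphenyl)silyl]oxy}methyl)-5-(3,4-dimethoxyphenyl)oxolan-2-one
Conditions: TBDPSCl, imidazole, DMF, rt
Reagents that add atoms: tert-butyl(chloro)diphenylsilane, CC(C)(C)[Si](Cl)(c1ccccc1)c1ccccc1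
Why: Silyl ether formation at the primary alcohol stops translactonisation and gives a bulky, base-stable group that later directs the enolate reactions.

**Step 6**
Reactants: 11 4-(benzyloxy)-3-methoxybenzaldehyde
Product: 12 [4-(benzyloxy)-3-methoxyphenyl]methanol
Conditions: NaBH4, MeOH, 0 °C
Reagents that add atoms: none
Why: Borohydride reduction of an aromatic aldehyde to the benzylic alcohol is clean and quantitative.

**Step 7**
Reactants: 12 benzylic alcohol
Product: 13 1-(benzyloxy)-4-(bromomethyl)-2-methoxybenzene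
Conditions: PBr3, Et2O, 0 °C; used at once
Reagents that add atoms: phosphorus tribromide, BrP(Br)Br
Why: Bromination of an activated benzylic alcohol with PBr3 (substitution via the phosphite ester) is fast at 0 °C.

**Step 8**
Reactants: 10 silyl-protected lactone; 13 benzylic bromide
Product: 14 (3S,4R,5S)-3-[4-(benzyloxy)-3-methoxybenzyl]-4-({[tert-butyl(diphenyl)silyl]oxy}methyl)-5-(3,4-dimethoxyphenyl)oxolan-2-one
Conditions: LiN(SiMe3)2, THF, −78 °C; 13, DMPU, −78 → −30 °C
Reagents that add atoms: none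
Why: Lactone enolate alkylation by a reactive benzylic bromide occurs anti to the C4 silyloxymethyl group (3,4-trans), and this C3 configuration is in any case erased in the next step.

**Step 9**
Reactants: 14 α-benzyl lactone
Product: 15 (3S,4R,5S)-3-[4-(benzyloxy)-3-methoxybenzyl]-4-({[tert-butyl(diphenyl)silyl]oxy}methyl)-5-(3,4-dimethoxyphenyl)-3-hydroxyoxolan-2-one
Conditions: KN(SiMe3)2, THF, −78 °C; (±)-trans-2-(phenylsulfonyl)-3-phenyloxaziridine, −78 °C; sat. NH4Cl
Reagents that add atoms: 2-(phenylsulfonyl)-3-phenyloxaziridine (Davis oxaziridine), O=S(=O)(c1ccccc1)N1OC1c1ccccc1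
Why: Davis enolate hydroxylation delivers oxygen to the planar potassium enolate on the face opposite the adjacent bulky CH2OTBDPS group, so the new tertiary OH is trans and the benzyl group cis to it, which is the (3S) centre of the target.

**Step 10**
Reactants: 15 α-hydroxy lactone
Product: 16 (3S,4R,5S)-3-[4-(benzyloxy)-3-methoxybenzyl]-4-({[tert-butyl(diphenyl)silyl]oxy}methyl)-5-(3,4-dimethoxyphenyl)-3-[(2-methoxypropan-2-yl)oxy]oxolan-2-one
Conditions: 2-methoxypropene (excess), PPTS (cat.), CH2Cl2, 0 °C → rt; Et3N quench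
Reagents that add atoms: 2-methoxypropene, COC(C)=C
Why: Acid-catalysed addition of the tertiary alcohol to the enol ether gives a mixed ketal that cannot migrate and that blocks later epoxide formation from the tertiary alkoxide.

**Step 11**
Reactants: 16 protected lactone
Product: 17 (1S,2R,3S)-3-[4-(benzyloxy)-3-methoxybenzyl]-2-({[tert-butyl(diphenyl)silyl]oxy}methyl)-1-(3,4-dimethoxyphenyl)-3-[(2-methoxypropan-2-yl)oxy]butane-1,4-diol
Conditions: LiBH4, THF, 0 °C → rt
Reagents that add atoms: none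
Why: Hydride reduction of the lactone to the 1,4-diol frees a benzylic secondary and a primary hydroxyl while the silyl ether, ketal and benzyl ether are inert and no stereocentre is affected.

**Step 12**
Reactants: 17 diol
Product: 19 (2S,3R,4S)-4-[4-(benzyloxy)-3-methoxybenzyl]-3-({[tert-butyl(diphenyl)silyl]oxy}methyl)-2-(3,4-dimethoxyphenyl)-4-[(2-methoxypropan-2-yl)oxy]oxolane, via primary tosylate 18 (not isolated)
Conditions: TsCl, Et3N, DMAP (cat.), CH2Cl2, 0 °C; crude, then NaH, THF, 0 °C → rt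
Reagents that add atoms: none
Why: Selective sulfonylation of the primary hydroxyl followed by intramolecular Williamson etherification (5-exo-tet SN2 at the primary carbon by the benzylic alkoxide) closes the oxolane without breaking the benzylic C–O bond, so that centre keeps its aldol-derived configuration.

**Step 13**
Reactants: 19 ketal-protected oxolane
Product: 20 (3S,4R,5S)-3-[4-(benzyloxy)-3-methoxybenzyl]-4-({[tert-butyl(diphenyl)silyl]oxy}methyl)-5-(3,4-dimethoxyphenyl)oxolan-3-ol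
Conditions: PPTS (cat.), MeOH, 0 °C
Reagents that add atoms: none
Why: Transketalisation removes the very acid-labile mixed ketal under conditions too mild to cleave the TBDPS ether or ionise the benzylic ring ether.

**Step 14**
Reactants: 20 tertiary alcohol
Product: 21 (3S,4R,5S)-3-[4-(benzyloxy)-3-methoxybenzyl]-4-({[tert-butyl(diphenyl)silyl]oxy}methyl)-5-(3,4-dimethoxyphenyl)oxolan-3-yl acetate
Conditions: Ac2O, DMAP, Et3N, CH2Cl2, 40 °C
Reagents that add atoms: acetic anhydride, CC(=O)OC(C)=O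
Why: DMAP-catalysed acylation through the N-acetylpyridinium ion acetylates the tertiary alcohol, which is the only free hydroxyl in the molecule.

**Step 15**
Reactants: 21 silyl-protected acetate
Product: 22 (3S,4R,5S)-3-[4-(benzyloxy)-3-methoxybenzyl]-5-(3,4-dimethoxyphenyl)-4-(hydroxymethyl)oxolan-3-yl acetate
Conditions: HF·pyridine, pyridine, THF, 0 °C → rt
Reagents that add atoms: none
Why: Fluoride-mediated desilylation in a pyridine-buffered, weakly acidic medium frees the primary alcohol without generating the alkoxide that would trigger tertiary-to-primary acetyl migration.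

**Step 16**
Reactants: 22 O-benzyl phenol ether
Product: 23 (3S,4R,5S)-5-(3,4-dimethoxyphenyl)-3-(4-hydroxy-3-methoxybenzyl)-4-(hydroxymethyl)oxolan-3-yl acetate (target)
Conditions: H2 (1 atm), Pd/C (10% palladium on carbon), EtOAc, rt, stop at full conversion
Reagents that add atoms: none
Why: Hydrogenolysis of the aryl benzyl ether is neutral and much faster than cleavage of the benzylic ring C–O bond, so the acetate and the oxolane survive.

**Compound list**
1 | (4S)-4-benzyl-1,3-oxazolidin-2-one | O=C1N[C@@H](Cc2ccccc2)CO1 | starting material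
2 | methyl 4-chloro-4-oxobutanoate | COC(=O)CCC(Cl)=O | starting material
3 | methyl 4-[(4S)-4-benzyl-2-oxo-1,3-oxazolidin-3-yl]-4-oxobutanoate | COC(=O)CCC(=O)N1C(=O)OC[C@@H]1Cc1ccccc1 | intermediate
4 | 3,4-dimethoxybenzaldehyde | COc1ccc(C=O)cc1OC | starting material
5 | methyl (3S,4S)-3-{[(4S)-4-benzyl-2-oxo-1,3-oxazolidin-3-yl]carbonyl}-4-(3,4-dimethoxyphenyl)-4-hydroxybutanoate | O[C@H](c1ccc(OC)c(OC)c1)[C@H](CC(=O)OC)C(=O)N1C(=O)OC[C@@H]1Cc1ccccc1 | intermediate (not isolated)
6 | (4S)-4-benzyl-3-{[(2S,3S)-2-(3,4-dimethoxyphenyl)-5-oxooxolan-3-yl]carbonyl}-1,3-oxazolidin-2-one | O=C1O[C@H](c2ccc(OC)c(OC)c2)[C@H](C1)C(=O)N1C(=O)OC[C@@H]1Cc1ccccc1 | intermediate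
7 | (2S,3S)-2-(3,4-dimethoxyphenyl)-5-oxooxolane-3-carboperoxoic acid | O=C1O[C@H](c2ccc(OC)c(OC)c2)[C@H](C1)C(=O)OO | intermediate (not isolated)
8 | (2S,3S)-2-(3,4-dimethoxyphenyl)-5-oxooxolane-3-carboxylic acid | O=C1O[C@H](c2ccc(OC)c(OC)c2)[C@H](C1)C(=O)O | intermediate
9 | (4R,5S)-5-(3,4-dimethoxyphenyl)-4-(hydroxymethyl)oxolan-2-one | O=C1O[C@H](c2ccc(OC)c(OC)c2)[C@H](C1)CO | intermediate
10 | (4R,5S)-4-({[tert-butyl(diphenyl)silyl]oxy}methyl)-5-(3,4-dimethoxyphenyl)oxolan-2-one | O=C1O[C@H](c2ccc(OC)c(OC)c2)[C@H](C1)CO[Si](c1ccccc1)(c1ccccc1)C(C)(C)C | intermediate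
11 | 4-(benzyloxy)-3-methoxybenzaldehyde | COc1cc(C=O)ccc1OCc1ccccc1 | starting material
12 | [4-(benzyloxy)-3-methoxyphenyl]methanol | COc1cc(CO)ccc1OCc1ccccc1 | intermediate
13 | 1-(benzyloxy)-4-(bromomethyl)-2-methoxybenzene | COc1cc(CBr)ccc1OCc1ccccc1 | intermediate
14 | (3S,4R,5S)-3-[4-(benzyloxy)-3-methoxybenzyl]-4-({[tert-butyl(diphenyl)silyl]oxy}methyl)-5-(3,4-dimethoxyphenyl)oxolan-2-one | COc1cc(C[C@@H]2C(=O)O[C@H](c3ccc(OC)c(OC)c3)[C@H]2CO[Si](c2ccccc2)(c2ccccc2)C(C)(C)C)ccc1OCc1ccccc1 | intermediate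
15 | (3S,4R,5S)-3-[4-(benzyloxy)-3-methoxybenzyl]-4-({[tert-butyl(diphenyl)silyl]oxy}methyl)-5-(3,4-dimethoxyphenyl)-3-hydroxyoxolan-2-one | COc1cc(C[C@@]2(O)C(=O)O[C@H](c3ccc(OC)c(OC)c3)[C@H]2CO[Si](c2ccccc2)(c2ccccc2)C(C)(C)C)ccc1OCc1ccccc1 | intermediate
16 | (3S,4R,5S)-3-[4-(benzyloxy)-3-methoxybenzyl]-4-({[tert-butyl(diphenyl)silyl]oxy}methyl)-5-(3,4-dimethoxyphenyl)-3-[(2-methoxypropan-2-yl)oxy]oxolan-2-one | COc1cc(C[C@@]2(OC(C)(C)OC)C(=O)O[C@H](c3ccc(OC)c(OC)c3)[C@H]2CO[Si](c2ccccc2)(c2ccccc2)C(C)(C)C)ccc1OCc1ccccc1 | intermediate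
17 | (1S,2R,3S)-3-[4-(benzyloxy)-3-methoxybenzyl]-2-({[tert-butyl(diphenyl)silyl]oxy}methyl)-1-(3,4-dimethoxyphenyl)-3-[(2-methoxypropan-2-yl)oxy]butane-1,4-diol | COc1cc(C[C@@](OC(C)(C)OC)(CO)[C@H](CO[Si](c2ccccc2)(c2ccccc2)C(C)(C)C)[C@H](O)c2ccc(OC)c(OC)c2)ccc1OCc1ccccc1 | intermediate
18 | (2S,3R,4S)-2-[4-(benzyloxy)-3-methoxybenzyl]-3-({[tert-butyl(diphenyl)silyl]oxy}methyl)-4-(3,4-dimethoxyphenyl)-4-hydroxy-2-[(2-methoxypropan-2-yl)oxy]butyl 4-methylbenzenesulfonate | COc1cc(C[C@@](OC(C)(C)OC)(COS(=O)(=O)c2ccc(C)cc2)[C@H](CO[Si](c2ccccc2)(c2ccccc2)C(C)(C)C)[C@H](O)c2ccc(OC)c(OC)c2)ccc1OCc1ccccc1 | intermediate (not isolated)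
19 | (2S,3R,4S)-4-[4-(benzyloxy)-3-methoxybenzyl]-3-({[tert-butyl(diphenyl)silyl]oxy}methyl)-2-(3,4-dimethoxyphenyl)-4-[(2-methoxypropan-2-yl)oxy]oxolane | COc1cc(C[C@@]2(OC(C)(C)OC)CO[C@H](c3ccc(OC)c(OC)c3)[C@H]2CO[Si](c2ccccc2)(c2ccccc2)C(C)(C)C)ccc1OCc1ccccc1 | intermediate
20 | (3S,4R,5S)-3-[4-(benzyloxy)-3-methoxybenzyl]-4-({[tert-butyl(diphenyl)silyl]oxy}methyl)-5-(3,4-dimethoxyphenyl)oxolan-3-ol | COc1cc(C[C@@]2(O)CO[C@H](c3ccc(OC)c(OC)c3)[C@H]2CO[Si](c2ccccc2)(c2ccccc2)C(C)(C)C)ccc1OCc1ccccc1 | intermediate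
21 | (3S,4R,5S)-3-[4-(benzyloxy)-3-methoxybenzyl]-4-({[tert-butyl(diphenyl)silyl]oxy}methyl)-5-(3,4-dimethoxyphenyl)oxolan-3-yl acetate | COc1cc(C[C@@]2(OC(C)=O)CO[C@H](c3ccc(OC)c(OC)c3)[C@H]2CO[Si](c2ccccc2)(c2ccccc2)C(C)(C)C)ccc1OCc1ccccc1 | intermediate
22 | (3S,4R,5S)-3-[4-(benzyloxy)-3-methoxybenzyl]-5-(3,4-dimethoxyphenyl)-4-(hydroxymethyl)oxolan-3-yl acetate | COc1cc(C[C@@]2(OC(C)=O)CO[C@H](c3ccc(OC)c(OC)c3)[C@H]2CO)ccc1OCc1ccccc1 | intermediate
23 | (3S,4R,5S)-5-(3,4-dimethoxyphenyl)-3-(4-hydroxy-3-methoxybenzyl)-4-(hydroxymethyl)oxolan-3-yl acetate | COc1cc(C[C@@]2(OC(C)=O)CO[C@H](c3ccc(OC)c(OC)c3)[C@H]2CO)ccc1O | target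

**Totals**
Total step count: 16. Longest linear sequence: 14 steps (steps 1–5 and 8–16); steps 6–7 are a two-step side branch.

**Three steps most likely to fail, with fallbacks**

Step 9 (enolate hydroxylation). The risk is incomplete facial selectivity or low conversion when forming the fully substituted carbinol. The fallback builds the carbinol from an epoxide instead; it sets out from 10 and comes back at 15, so steps 6–9 are no longer needed. The lithium enolate of 10 is trapped with [Me2N=CH2]I (Mannich reaction) to give the α-(dimethylaminomethyl) lactone F1. MeI converts it into the trimethylammonium iodide F2, and NaHCO3 eliminates this to the α-methylene lactone F3. Dimethyldioxirane in acetone epoxidises the exocyclic alkene from the face opposite the CH2OTBDPS group to give the spiro-epoxide F4. [4-(Benzyloxy)-3-methoxyphenyl]magnesium bromide F5, made from 1-(benzyloxy)-4-bromo-2-methoxybenzene and Mg, is then added with catalytic CuBr·SMe2 in THF at −40 °C. It opens F4 at the epoxide CH2 carbon and gives 15 with the same configuration.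

Step 12 (tosylation and ring closure). The risks are slow displacement at the neopentyl-type carbon, silyl migration under NaH, or loss of the mixed ketal. The fallback changes the ring-forming logic to reductive deoxygenation of a lactol; it sets out from 15 and comes back at 20, so steps 10, 11 and 13 fall away. (i-Bu)2AlH in CH2Cl2 at −78 °C reduces the lactone of 15 to the lactol F6 (anomer mixture). Et3SiH with BF3·OEt2 at −78 °C then reduces the derived oxocarbenium ion, leaving the ring oxygen and the benzylic centre in place, to give 20.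

Step 15 (desilylation next to the tertiary acetate). The risk is acetyl migration to the freed primary hydroxyl or sluggish TBDPS cleavage. The fallback frees the primary hydroxyl enzymatically instead; it sets out from 20 and comes back at 22. Bu4NF in THF removes the silyl group before any acetate is present, giving the diol F7. Ac2O, DMAP and Et3N at 40 °C acetylate both hydroxyls to the diacetate F8. Immobilised Candida antarctica lipase B with butan-1-ol in tert-butyl methyl ether at rt then cleaves only the primary acetate under neutral conditions and gives 22.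

**Further compounds**
F1 | step 9 | (3R,4R,5S)-4-({[tert-butyl(diphenyl)silyl]oxy}methyl)-5-(3,4-dimethoxyphenyl)-3-[(dimethylamino)methyl]oxolan-2-one | CN(C)C[C@@H]1C(=O)O[C@H](c2ccc(OC)c(OC)c2)[C@H]1CO[Si](c1ccccc1)(c1ccccc1)C(C)(C)C
F2 | step 9 | {[(3R,4R,5S)-4-({[tert-butyl(diphenyl)silyl]oxy}methyl)-5-(3,4-dimethoxyphenyl)-2-oxooxolan-3-yl]methyl}trimethylammonium iodide | C[N+](C)(C)C[C@@H]1C(=O)O[C@H](c2ccc(OC)c(OC)c2)[C@H]1CO[Si](c1ccccc1)(c1ccccc1)C(C)(C)C.[I-]
F3 | step 9 | (4R,5S)-4-({[tert-butyl(diphenyl)silyl]oxy}methyl)-5-(3,4-dimethoxyphenyl)-3-methylideneoxolan-2-one | C=C1C(=O)O[C@H](c2ccc(OC)c(OC)c2)[C@H]1CO[Si](c1ccccc1)(c1ccccc1)C(C)(C)C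
F4 | step 9 | (3R,6S,7R)-7-({[tert-butyl(diphenyl)silyl]oxy}methyl)-6-(3,4-dimethoxyphenyl)-1,5-dioxaspiro[2.4]heptan-4-one | C1O[C@@]12C(=O)O[C@H](c3ccc(OC)c(OC)c3)[C@H]2CO[Si](c2ccccc2)(c2ccccc2)C(C)(C)C
F5 | step 9 | [4-(benzyloxy)-3-methoxyphenyl]magnesium bromide | COc1cc([Mg]Br)ccc1OCc1ccccc1
F6 | step 12 | (3S,4R,5S)-3-[4-(benzyloxy)-3-methoxybenzyl]-4-({[tert-butyl(diphenyl)silyl]oxy}methyl)-5-(3,4-dimethoxyphenyl)oxolane-2,3-diol (anomer mixture) | COc1cc(C[C@@]2(O)C(O)O[C@H](c3ccc(OC)c(OC)c3)[C@H]2CO[Si](c2ccccc2)(c2ccccc2)C(C)(C)C)ccc1OCc1ccccc1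
F7 | step 15 | (3S,4R,5S)-3-[4-(benzyloxy)-3-methoxybenzyl]-5-(3,4-dimethoxyphenyl)-4-(hydroxymethyl)oxolan-3-ol | COc1cc(C[C@@]2(O)CO[C@H](c3ccc(OC)c(OC)c3)[C@H]2CO)ccc1OCc1ccccc1
F8 | step 15 | [(2S,3R,4S)-4-acetoxy-4-[4-(benzyloxy)-3-methoxybenzyl]-2-(3,4-dimethoxyphenyl)oxolan-3-yl]methyl acetate | COc1cc(C[C@@]2(OC(C)=O)CO[C@H](c3ccc(OC)c(OC)c3)[C@H]2COC(C)=O)ccc1OCc1ccccc1
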